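## Retrosynthetic overview

1. The target comes from its all-cis tosylate by base: C2 epimerises to the 2,3-trans arrangement and the phenol is unmasked.
2. Ring B comes from a two-carbon ring expansion: 4,5-dimethoxybenzyne (ring A) inserts into the C(=O)–C(aryl) bond of a 2-aryl-3,4-dimethylcyclobutanone enolate (net 1,2-acyl shift). Protonation of C4 anti to the methyl groups gives the 3,4-cis relationship.
3. The cyclobutanone comes from an auxiliary-controlled keteniminium + cis-2-butene [2+2] cycloaddition, which sets C3, the stereocentre that steers the others.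
4. The arylacetamide comes from a benzylic chloride, CO and a C2-symmetric pyrrolidine. The chloride comes from chloromethylation of 2-methoxyphenyl tosylate (ring C, from catechol), and the benzyne source from dibromoveratrole (from catechol).
5. Ring order: rings A and C are bought as catechol; the cyclobutane is made first and is then expanded to ring B in the key step.

The route is written for the enantiomer of auxiliary 9 that gives the (3S)-cyclobutanone 14 as drawn.

## Route

Step 1
Reactants: 1 catechol
Product: 2 1,2-dimethoxybenzene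
Conditions: MeI (2.5 equiv), K2CO3, acetone, reflux
Reagents that add atoms: iodomethane, CI
Why: Williamson ether synthesis; both phenoxides are methylated.

Step 2
Reactants: 2 1,2-dimethoxybenzene
Product: 3 1,2-dibromo-4,5-dimethoxybenzene
Conditions: Br2 (2.1 equiv), AcOH, 0 °C → rt
Reagents that add atoms: bromine, BrBr
Why: Electrophilic aromatic bromination; each bromine enters para to a methoxy group, giving the symmetrical benzyne precursor.

Step 3
Reactants: 1 catechol
Product: 5 2-methoxyphenyl 4-methylbenzenesulfonate, via 2-hydroxyphenyl 4-methylbenzenesulfonate 4 (not isolated)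
Conditions: TsCl (1.0 equiv), K2CO3, acetone, 0 °C → rt; then MeI, 56 °C
Reagents that add atoms: 4-methylbenzenesulfonyl chloride, Cc1ccc(cc1)S(Cl)(=O)=O; iodomethane, CI
Why: Mono-O-sulfonylation (the second hydroxyl is deactivated once the first is sulfonylated) followed by Williamson methylation in the same pot; the tosylate protects the phenol and directs the next substitution.

Step 4
Reactants: 5 2-methoxyphenyl 4-methylbenzenesulfonate; 6 formaldehyde (as paraformaldehyde)
Product: 7 5-(chloromethyl)-2-methoxyphenyl 4-methylbenzenesulfonate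
Conditions: (CH2O)n, HCl (g), ZnCl2 (cat.), AcOH, 50 °C
Reagents that add atoms: hydrogen chloride, Cl
Why: Blanc chloromethylation; substitution goes para to the activating methoxy group and not para to the deactivating tosyloxy group, which fixes the 3-oxy-4-methoxy pattern of ring C.

Step 5
Reactants: 7 5-(chloromethyl)-2-methoxyphenyl 4-methylbenzenesulfonate; 8 carbon monoxide; 9 trans-2,5-dimethylpyrrolidine (the enantiomer that delivers the drawn configuration of 14)
Product: 10 5-[2-(trans-2,5-dimethylpyrrolidin-1-yl)-2-oxoethyl]-2-methoxyphenyl 4-methylbenzenesulfonate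
Conditions: Pd(OAc)2 (2 mol %), Xantphos (3 mol %), CO (1 atm), K2CO3, toluene, 80 °C
Reagents that add atoms: none
Why: Palladium-catalysed aminocarbonylation (oxidative addition of the benzylic chloride to zerovalent palladium, CO insertion, aminolysis of the acyl-palladium); the hindered amine is slow in direct N-benzylation and the aryl tosylate is inert under these conditions.

Step 6
Reactants: 10 the arylacetamide; 11 cis-2-butene
Product: 14 (2S,3S,4R)-2-[4-methoxy-3-(tosyloxy)phenyl]-3,4-dimethylcyclobutan-1-one, via keteniminium triflate 12 (not isolated), via cyclobutaniminium triflate 13 (not isolated)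
Conditions: Tf2O, 2,4,6-collidine, cis-2-butene (10 equiv), ClCH2CH2Cl, −20 → 40 °C (sealed tube); then H2O, rt
Reagents that add atoms: water, O
Why: Ghosez keteniminium–alkene [2+2] cycloaddition; the cis geometry of the alkene is kept (3,4-cis methyls) and the C2-symmetric auxiliary decides which alkene carbon bonds to the iminium carbon, setting C3 and C4; hydrolysis releases the ketone and the auxiliary, and the aryl-bearing C2 is epimerisable and is destroyed in step 7.

Step 7
Reactants: 14 the cyclobutanone; 3 1,2-dibromo-4,5-dimethoxybenzene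
Product: 19 (2R,3R,4R)-6,7-dimethoxy-4-[4-methoxy-3-(tosyloxy)phenyl]-2,3-dimethyl-3,4-dihydronaphthalen-1(2H)-one (all-cis), via sodium cyclobutenolate 15 (not isolated), via 4,5-dimethoxybenzyne 16 (not isolated), via tricyclic benzocyclobutenoxide 17 (not isolated), via ring-expanded benzylic anion 18 (not isolated)
Conditions: NaH, THF, 0 °C → rt; then 3 (1.3 equiv), n-BuLi (1.3 equiv), −78 → −20 °C; then AcOH, −78 °C
Reagents that add atoms: none
Why: Proposed new method: aryne σ-insertion ring expansion of a 2-arylcyclobutanone – enolate 15 adds through its benzylic carbon to the symmetrical benzyne 16 (from 3 by bromine–lithium exchange and loss of LiBr), the aryl anion formed closes onto the strained cyclobutanone carbonyl to give alkoxide 17, and strain-driven retro-aldol-type fragmentation of the old C1–C2 bond (a stepwise, anionic 1,2-acyl shift from carbon to the arene, four- to six-membered ring) gives the doubly benzylic, carbonyl-conjugated anion 18; protonation at C4 from the face opposite the two cis methyl groups puts the aryl group cis to the C3 methyl, while C3 is carried through untouched; the closest known reaction type is the acyl-alkylation of arynes by β-ketoester and benzyl ketone enolates, which has not been shown on cyclobutanones or with stereocontrol in the final protonation.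

Step 8
Reactants: 19 the all-cis tetralone tosylate
Product: 20 (2S,3R,4R)-4-(3-hydroxy-4-methoxyphenyl)-6,7-dimethoxy-2,3-dimethyl-3,4-dihydronaphthalen-1(2H)-one
Conditions: KOH, 1,4-dioxane/H2O (1:1), 90 °C, Ar; then 1 M HCl
Reagents that add atoms: none
Why: Hydroxide cleaves the aryl sulfonate at sulfur and equilibrates C2 through the enolate to the 2,3-trans isomer (both methyls equatorial, aryl pseudo-axial); C3 is not acidic and the C4–H lies near the plane of ring A, so neither is scrambled.

## Compound list

1 | catechol (benzene-1,2-diol) | Oc1ccccc1O | starting material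
2 | 1,2-dimethoxybenzene | COc1ccccc1OC | intermediate
3 | 1,2-dibromo-4,5-dimethoxybenzene | COc1cc(Br)c(Br)cc1OC | intermediate
4 | 2-hydroxyphenyl 4-methylbenzenesulfonate | Oc1ccccc1OS(=O)(=O)c1ccc(C)cc1 | intermediate
5 | 2-methoxyphenyl 4-methylbenzenesulfonate | COc1ccccc1OS(=O)(=O)c1ccc(C)cc1 | intermediate
6 | formaldehyde (used as paraformaldehyde) | C=O | starting material
7 | 5-(chloromethyl)-2-methoxyphenyl 4-methylbenzenesulfonate | COc1ccc(CCl)cc1OS(=O)(=O)c1ccc(C)cc1 | intermediate
8 | carbon monoxide | [C-]#[O+] | starting material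
9 | trans-2,5-dimethylpyrrolidine (auxiliary, one enantiomer; its stereocentres are left unspecified in the SMILES of 9, 10, 12, 13 and F6) | CC1CCC(C)N1 | starting material
10 | 5-[2-(trans-2,5-dimethylpyrrolidin-1-yl)-2-oxoethyl]-2-methoxyphenyl 4-methylbenzenesulfonate | CC1CCC(C)N1C(=O)Cc1ccc(OC)c(OS(=O)(=O)c2ccc(C)cc2)c1 | intermediate
11 | cis-2-butene ((Z)-but-2-ene) | C/C=C\C | starting material
12 | 1-{2-[4-methoxy-3-(tosyloxy)phenyl]ethenylidene}-trans-2,5-dimethylpyrrolidinium triflate (keteniminium salt) | CC1CCC(C)[N+]1=C=Cc1ccc(OC)c(OS(=O)(=O)c2ccc(C)cc2)c1.[O-]S(=O)(=O)C(F)(F)F | intermediate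
13 | 1-{(2S,3S,4R)-2-[4-methoxy-3-(tosyloxy)phenyl]-3,4-dimethylcyclobutylidene}-trans-2,5-dimethylpyrrolidinium triflate | CC1CCC(C)[N+]1=C1[C@H](C)[C@H](C)[C@H]1c1ccc(OC)c(OS(=O)(=O)c2ccc(C)cc2)c1.[O-]S(=O)(=O)C(F)(F)F | intermediate
14 | (2S,3S,4R)-2-[4-methoxy-3-(tosyloxy)phenyl]-3,4-dimethylcyclobutan-1-one (methyls cis, aryl trans to the C3 methyl; the C2 epimer gives the same enolate) | O=C1[C@H](C)[C@H](C)[C@H]1c1ccc(OC)c(OS(=O)(=O)c2ccc(C)cc2)c1 | intermediate
15 | sodium (3S,4R)-2-[4-methoxy-3-(tosyloxy)phenyl]-3,4-dimethylcyclobut-1-en-1-olate | [Na+].[O-]C1=C(c2ccc(OC)c(OS(=O)(=O)c3ccc(C)cc3)c2)[C@@H](C)[C@H]1C | intermediate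
16 | 4,5-dimethoxybenzyne | COC1=CC#CC=C1OC | intermediate
17 | sodium tricyclic benzocyclobutenoxide (ring A fused cis across the former C1–C2 bond, on the face opposite the two methyls) | [Na+].[O-][C@]12[C@H](C)[C@H](C)[C@@]1(c1ccc(OC)c(OS(=O)(=O)c3ccc(C)cc3)c1)c1cc(OC)c(OC)cc21 | intermediate
18 | sodium (2R,3R)-6,7-dimethoxy-4-[4-methoxy-3-(tosyloxy)phenyl]-2,3-dimethyl-1-oxo-1,2,3,4-tetrahydronaphthalen-4-ide (delocalised dienolate) | [Na+].COc1ccc([C-]2c3cc(OC)c(OC)cc3C(=O)[C@H](C)[C@@H]2C)cc1OS(=O)(=O)c1ccc(C)cc1 | intermediate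
19 | (2R,3R,4R)-6,7-dimethoxy-4-[4-methoxy-3-(tosyloxy)phenyl]-2,3-dimethyl-3,4-dihydronaphthalen-1(2H)-one (all-cis) | COc1ccc([C@@H]2c3cc(OC)c(OC)cc3C(=O)[C@H](C)[C@@H]2C)cc1OS(=O)(=O)c1ccc(C)cc1 | intermediate
20 | (2S,3R,4R)-4-(3-hydroxy-4-methoxyphenyl)-6,7-dimethoxy-2,3-dimethyl-3,4-dihydronaphthalen-1(2H)-one | COc1ccc([C@@H]2c3cc(OC)c(OC)cc3C(=O)[C@@H](C)[C@@H]2C)cc1O | target

## Step count and risks

Total steps: 8. Longest linear sequence: 6 (steps 3, 4, 5, 6, 7, 8 from catechol); steps 1 and 2 form the short branch that joins at step 7.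

**Step 7 (the proposed ring expansion).** It may fail through oligomerisation of the benzyne, O-arylation or over-arylation of anion 18, or through poor facial selectivity in the C4 protonation. The fallback uses known chemistry, sets out from 14 (together with 2) and comes back at 19. Baeyer–Villiger oxidation of 14 (mCPBA, NaHCO3, CH2Cl2; the benzylic carbon migrates) gives (3R,4S,5S)-5-[4-methoxy-3-(tosyloxy)phenyl]-3,4-dimethyloxolan-2-one F1. Friedel–Crafts alkylation of 2 by F1 (TfOH, CH2Cl2, 0 °C) then follows; the arene is expected to attack the benzylic cation anti to the carboxyl-bearing chain, which corresponds to the 3,4-cis series, but this selectivity would have to be checked and the isomers separated if needed. It gives (2R,3R,4S)-4-(3,4-dimethoxyphenyl)-4-[4-methoxy-3-(tosyloxy)phenyl]-2,3-dimethylbutanoic acid F2. Cyclisation of F2 with Eaton's reagent (P2O5 in MeSO3H, 40 °C) acylates the dimethoxyphenyl ring only, the tosyloxy-bearing ring being deactivated, and gives 19; any C2 epimer converges on 20 in step 8.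

**Step 6 (auxiliary-controlled [2+2]).** The hindered keteniminium may react poorly with an unactivated gaseous alkene, and the level of induction is not secured. The fallback sets out from 7 and comes back at 14. Aminocarbonylation of 7 with pyrrolidine (as in step 5) gives the achiral amide 2-methoxy-5-[2-oxo-2-(pyrrolidin-1-yl)ethyl]phenyl 4-methylbenzenesulfonate F3, whose less hindered keteniminium adds cis-2-butene more readily. Hydrolysis gives racemic 2-[4-methoxy-3-(tosyloxy)phenyl]-3,4-dimethylcyclobutan-1-one F4, which is resolved by preparative chromatography on a chiral stationary phase to give 14.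

**Step 5 (aminocarbonylation with a hindered amine).** Direct N-benzylation of 9 or slow aminolysis of the acyl-palladium may dominate. The fallback sets out from 5 and 9 and comes back at 10. Bromination of 5 (Br2, AcOH; para to the methoxy group) gives 5-bromo-2-methoxyphenyl 4-methylbenzenesulfonate F5. Acetylation of 9 (acetyl chloride, Et3N) gives 1-(trans-2,5-dimethylpyrrolidin-1-yl)ethan-1-one F6. Palladium-catalysed α-arylation of the lithium enolate of F6 with F5 (LiN(SiMe3)2, Pd(dba)2, P(t-Bu)3, toluene, rt) gives 10.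

## Further compounds

F1 | step 7 | (3R,4S,5S)-5-[4-methoxy-3-(tosyloxy)phenyl]-3,4-dimethyloxolan-2-one | O=C1[C@H](C)[C@H](C)[C@@H](c2ccc(OC)c(OS(=O)(=O)c3ccc(C)cc3)c2)O1
F2 | step 7 | (2R,3R,4S)-4-(3,4-dimethoxyphenyl)-4-[4-methoxy-3-(tosyloxy)phenyl]-2,3-dimethylbutanoic acid | OC(=O)[C@H](C)[C@H](C)[C@@H](c1ccc(OC)c(OC)c1)c1ccc(OC)c(OS(=O)(=O)c2ccc(C)cc2)c1
F3 | step 6 | 2-methoxy-5-[2-oxo-2-(pyrrolidin-1-yl)ethyl]phenyl 4-methylbenzenesulfonate | COc1ccc(CC(=O)N2CCCC2)cc1OS(=O)(=O)c1ccc(C)cc1
F4 | step 6 | racemic 2-[4-methoxy-3-(tosyloxy)phenyl]-3,4-dimethylcyclobutan-1-one (1:1 mixture of 14 and its enantiomer) | O=C1[C@H](C)[C@H](C)[C@H]1c1ccc(OC)c(OS(=O)(=O)c2ccc(C)cc2)c1.O=C1[C@@H](C)[C@@H](C)[C@@H]1c1ccc(OC)c(OS(=O)(=O)c2ccc(C)cc2)c1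
F5 | step 5 | 5-bromo-2-methoxyphenyl 4-methylbenzenesulfonate | COc1ccc(Br)cc1OS(=O)(=O)c1ccc(C)cc1
F6 | step 5 | 1-(trans-2,5-dimethylpyrrolidin-1-yl)ethan-1-one | CC1CCC(C)N1C(C)=O
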